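Ring B, numbered from its butanoyl carbon C1, is disconnected at C1–C2 and C5–C6. Its carbons alternate between oxygen-bearing (C2, C4, C6) and carbon-bearing (C1 acyl; C3 and C5 with the CH2 links to rings A), the signature of a β-ketoester dienol ether (C2–C5) joined to an acylated ynol ether (C6, C1). A single benzannulation of diene 11 with ethoxy ynone 16 should therefore deliver the hexasubstituted central ring with its ketone in place. Diene 11 is the bis(trimethylsilyl) dienol ether of a 2,4-bis(arylmethyl)acetoacetate and already holds both bridges and both rings A as methyl ethers; acylation of rings A and ether cleavage complete the route.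

Key step: step 8

Remark: the target is achiral. Compounds 8 and 15 are racemic and 17 is a racemic mixture of diastereomers; each of these centres disappears in the next event. The double-bond geometries drawn for 7, 9, 10 and 11 are the expected ones and none reaches the product.

Remark: the two arylmethyl arms of 11 are identical, so ketoester 8 is assembled by self-condensation of ester 6. This avoids a 2,4,6-trialkoxybenzyl halide, a type that ionises and self-alkylates readily.

Step 1
Reactants: 1 1,3,5-trimethoxy-2-methylbenzene (2,4,6-trimethoxytoluene)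
Product: 3 2,4,6-trimethoxy-3-methylbenzaldehyde, via aryl iminium chloride 2 (not isolated)
Conditions: POCl3, DMF, 0 to 25 °C; then ice–water
Reagents that add atoms: N,N-dimethylformamide, CN(C)C=O; water, O
Why: Vilsmeier–Haack formylation should occur at one of the two equivalent free ring carbons of 1, each flanked by two methoxy groups, and the electron-poor iminium ion 2 resists a second attack, so one aldehyde is expected after hydrolysis.

Step 2
Reactants: 3 2,4,6-trimethoxy-3-methylbenzaldehyde; 4 methyl 2-(triphenyl-λ5-phosphanylidene)acetate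
Product: 5 methyl (2E)-3-(2,4,6-trimethoxy-3-methylphenyl)prop-2-enoate
Conditions: toluene, 110 °C
Reagents that add atoms: none
Why: Wittig olefination with a stabilised ylide tolerates the hindered, electron-rich aldehyde at elevated temperature and should give the E-enoate, whose geometry is removed in step 3.

Step 3
Reactants: 5 methyl (2E)-3-(2,4,6-trimethoxy-3-methylphenyl)prop-2-enoate
Product: 6 methyl 3-(2,4,6-trimethoxy-3-methylphenyl)propanoate
Conditions: H2 (1 atm), Pd on carbon (10% Pd), EtOAc, 20 °C
Reagents that add atoms: none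
Why: Heterogeneous catalytic hydrogenation should saturate the conjugated C=C bond while the ester, the aryl ethers and the arene stay untouched at ambient pressure.

Step 4
Reactants: 6 methyl 3-(2,4,6-trimethoxy-3-methylphenyl)propanoate (two molecules)
Product: 8 methyl 3-oxo-5-(2,4,6-trimethoxy-3-methylphenyl)-2-[(2,4,6-trimethoxy-3-methylphenyl)methyl]pentanoate, via sodium enolate 7 (not isolated)
Conditions: NaH (0.6 equiv per ester), cat. MeOH, THF, 65 °C; then AcOH, 0 °C
Reagents that add atoms: none
Why: Claisen self-condensation of 6 is driven by deprotonation of the β-ketoester to 7 and places the two identical arylmethyl arms at C2 and C4 in one operation, with the C2 stereocentre formed racemic and erased in step 5.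

Step 5
Reactants: 8 methyl 3-oxo-5-(2,4,6-trimethoxy-3-methylphenyl)-2-[(2,4,6-trimethoxy-3-methylphenyl)methyl]pentanoate
Product: 9 methyl (2Z)-5-(2,4,6-trimethoxy-3-methylphenyl)-2-[(2,4,6-trimethoxy-3-methylphenyl)methyl]-3-[(trimethylsilyl)oxy]pent-2-enoate
Conditions: Me3SiCl, Et3N, toluene, 20 °C, 72 h; filtration under argon
Reagents that add atoms: chlorotrimethylsilane, C[Si](C)(C)Cl
Why: Soft enolisation and O-silylation of a β-ketoester with a chlorosilane and a tertiary amine is the standard first stage towards 1,3-bis(silyloxy)dienes and is known for 2-alkyl acetoacetates, and either enol ether geometry would serve in step 6.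

Step 6
Reactants: 9 methyl (2Z)-5-(2,4,6-trimethoxy-3-methylphenyl)-2-[(2,4,6-trimethoxy-3-methylphenyl)methyl]-3-[(trimethylsilyl)oxy]pent-2-enoate
Product: 11 (1Z,3Z)-1-methoxy-2,4-bis[(2,4,6-trimethoxy-3-methylphenyl)methyl]-1,3-bis[(trimethylsilyl)oxy]buta-1,3-diene, via lithium dienolate 10 (not isolated)
Conditions: LiN(CHMe2)2, THF, −78 °C; then Me3SiCl, −78 to 20 °C; LiCl removed by filtration from pentane, diene used crude
Reagents that add atoms: chlorotrimethylsilane, C[Si](C)(C)Cl
Why: Kinetic γ-deprotonation of the β-silyloxy enoate gives the extended ester dienolate 10 (the CH2 on C2 is not activated by the ester) and O-silylation gives the ketene acetal, with the 3Z geometry set by avoidance of allylic strain between the C2 and C4 substituents and the C1 geometry being of no consequence.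

Step 7
Reactants: 12 ethoxyethyne; 13 N-methoxy-N-methylbutanamide
Product: 16 1-ethoxyhex-1-yn-3-one, via ethoxyethynyllithium 14 (not isolated), via tetrahedral lithium adduct 15 (not isolated)
Conditions: n-BuLi, THF, −78 °C; then 13, −78 to −20 °C; AcOH, −78 °C; rapid filtration through neutral alumina
Reagents that add atoms: none
Why: Acylation of a lithium acetylide by a Weinreb amide stops at the ketone because the chelated adduct 15 survives until the quench, a standard way to 1-alkoxyalk-1-yn-3-ones.

Step 8
Reactants: 11 (1Z,3Z)-1-methoxy-2,4-bis[(2,4,6-trimethoxy-3-methylphenyl)methyl]-1,3-bis[(trimethylsilyl)oxy]buta-1,3-diene; 16 1-ethoxyhex-1-yn-3-one (1.5 equiv)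
Product: 19 1-{2-ethoxy-4,6-dihydroxy-3,5-bis[(2,4,6-trimethoxy-3-methylphenyl)methyl]phenyl}butan-1-one, via cyclohexadiene cycloadduct 17 (not isolated), via monosilyl aryl ether 18 (not isolated)
Conditions: toluene (concentrated), argon, 20 to 70 °C; then dilute aq. HCl, THF, 20 °C
Reagents that add atoms: none
Why: Proposed new method: the electron-rich diene 11 should add to the ketone-conjugated triple bond of 16 in a strongly asynchronous [4+2] cycloaddition, whose stepwise limit is Mukaiyama–Michael attack of diene C4 on the OEt-bearing alkyne carbon followed by 6-exo-trig Claisen-type attack of the allenolate carbon on the ester-derived C1; the adduct 17 should aromatise by loss of MeOSiMe3 and enolisation to 18, and dilute acid then removes the remaining silyl group. The closest known reaction type is the thermal benzannulation of 1-alkoxy-1,3-bis(silyloxy)buta-1,3-dienes with acetylenic ketones and esters to resorcinols, which has not been shown with a 1-alkoxyalk-1-yn-3-one as the two-carbon partner. Ring B closes as a six-membered carbocycle by the two bonds C5–C6 and C1–C2 of the target numbering, both made from the diene termini in one operation. No stereocentre is created in 19, since the two sp3 ring carbons of 17 are lost on aromatisation. The step needs a single regiochemistry and the [4+2] rather than the [3+3] mode: the first follows from pairing the most nucleophilic diene terminus C4 with the alkyne carbon β to the ketone, and the second from the arylmethyl group on diene C2, because aldol closure onto the ketone would give a quaternary carbon that cannot aromatise and can revert. The ethoxy group stays because it sits on an sp2 carbon of 17, so that only the methoxy group of the sp3 ketal carbon can depart.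

Step 9
Reactants: 19 1-{2-ethoxy-4,6-dihydroxy-3,5-bis[(2,4,6-trimethoxy-3-methylphenyl)methyl]phenyl}butan-1-one; 20 butanoyl chloride (3 equiv)
Product: 21 1-{3,5-bis[(3-butanoyl-2,4,6-trimethoxy-5-methylphenyl)methyl]-2-ethoxy-4,6-dihydroxyphenyl}butan-1-one
Conditions: AlCl3, CH2Cl2, −20 to 0 °C; aq. HCl; then K2CO3, MeOH, 20 °C (cleaves any O-butanoate)
Reagents that add atoms: none
Why: Friedel–Crafts acylation can only occur at the one unsubstituted carbon of each ring A, which is flanked by two methoxy groups and as activated as a phloroglucinol trimethyl ether position, whereas ring B is fully substituted and deactivated by its ketone, and any early loss of an ether ortho to a new ketone is harmless because step 10 removes all of them.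

Step 10
Reactants: 21 1-{3,5-bis[(3-butanoyl-2,4,6-trimethoxy-5-methylphenyl)methyl]-2-ethoxy-4,6-dihydroxyphenyl}butan-1-one
Product: 22 1-{3,5-bis[(3-butanoyl-2,4,6-trihydroxy-5-methylphenyl)methyl]-2,4,6-trihydroxyphenyl}butan-1-one (CNP0296563.0)
Conditions: BBr3 (about 12 equiv), CH2Cl2, −78 to 20 °C; then H2O, 0 °C
Reagents that add atoms: none
Why: Lewis-acid ether cleavage with BBr3 (bromide attack on the O-alkyl carbon of each boron-complexed ether) should remove the six methyl groups and the ethyl group, five of them assisted by chelation to a neighbouring ketone, while the three acyl groups lower the basicity of all rings and so should protect the diarylmethane links from ipso-protonation.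

Compound list
1 | 1,3,5-trimethoxy-2-methylbenzene (2,4,6-trimethoxytoluene) | Cc1c(OC)cc(OC)cc1OC | starting material
2 | N,N-dimethyl-1-(2,4,6-trimethoxy-3-methylphenyl)methaniminium chloride | C[N+](C)=Cc1c(OC)cc(OC)c(C)c1OC.[Cl-] | intermediate
3 | 2,4,6-trimethoxy-3-methylbenzaldehyde | O=Cc1c(OC)cc(OC)c(C)c1OC | intermediate
4 | methyl 2-(triphenyl-λ5-phosphanylidene)acetate | COC(=O)C=P(c1ccccc1)(c1ccccc1)c1ccccc1 | starting material
5 | methyl (2E)-3-(2,4,6-trimethoxy-3-methylphenyl)prop-2-enoate | COC(=O)/C=C/c1c(OC)cc(OC)c(C)c1OC | intermediate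
6 | methyl 3-(2,4,6-trimethoxy-3-methylphenyl)propanoate | COC(=O)CCc1c(OC)cc(OC)c(C)c1OC | intermediate
7 | sodium (2Z)-1-methoxy-1-oxo-5-(2,4,6-trimethoxy-3-methylphenyl)-2-[(2,4,6-trimethoxy-3-methylphenyl)methyl]pent-2-en-3-olate | [Na+].COC(=O)/C(Cc1c(OC)cc(OC)c(C)c1OC)=C(\[O-])CCc1c(OC)cc(OC)c(C)c1OC | intermediate
8 | methyl 3-oxo-5-(2,4,6-trimethoxy-3-methylphenyl)-2-[(2,4,6-trimethoxy-3-methylphenyl)methyl]pentanoate (racemic; labile C2 centre) | COC(=O)C(Cc1c(OC)cc(OC)c(C)c1OC)C(=O)CCc1c(OC)cc(OC)c(C)c1OC | intermediate
9 | methyl (2Z)-5-(2,4,6-trimethoxy-3-methylphenyl)-2-[(2,4,6-trimethoxy-3-methylphenyl)methyl]-3-[(trimethylsilyl)oxy]pent-2-enoate | COC(=O)/C(Cc1c(OC)cc(OC)c(C)c1OC)=C(\O[Si](C)(C)C)CCc1c(OC)cc(OC)c(C)c1OC | intermediate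
10 | lithium (1E,3Z)-1-methoxy-2,4-bis[(2,4,6-trimethoxy-3-methylphenyl)methyl]-3-[(trimethylsilyl)oxy]buta-1,3-dien-1-olate | [Li+].CO/C([O-])=C(Cc1c(OC)cc(OC)c(C)c1OC)/C(O[Si](C)(C)C)=C/Cc1c(OC)cc(OC)c(C)c1OC | intermediate
11 | (1Z,3Z)-1-methoxy-2,4-bis[(2,4,6-trimethoxy-3-methylphenyl)methyl]-1,3-bis[(trimethylsilyl)oxy]buta-1,3-diene | CO/C(O[Si](C)(C)C)=C(Cc1c(OC)cc(OC)c(C)c1OC)/C(O[Si](C)(C)C)=C/Cc1c(OC)cc(OC)c(C)c1OC | intermediate
12 | ethoxyethyne | CCOC#C | starting material
13 | N-methoxy-N-methylbutanamide | CCCC(=O)N(C)OC | starting material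
14 | (ethoxyethynyl)lithium | CCOC#C[Li] | intermediate
15 | lithium 1-ethoxy-3-[methoxy(methyl)amino]hex-1-yn-3-olate (racemic) | [Li+].CCCC([O-])(C#COCC)N(C)OC | intermediate
16 | 1-ethoxyhex-1-yn-3-one | CCCC(=O)C#COCC | intermediate
17 | 1-{2-ethoxy-6-methoxy-3,5-bis[(2,4,6-trimethoxy-3-methylphenyl)methyl]-4,6-bis[(trimethylsilyl)oxy]cyclohexa-1,4-dien-1-yl}butan-1-one (racemic; configuration at ring C3 and C6 not controlled, both centres lost on aromatisation) | CCCC(=O)C1=C(OCC)C(Cc2c(OC)cc(OC)c(C)c2OC)C(O[Si](C)(C)C)=C(Cc2c(OC)cc(OC)c(C)c2OC)C1(OC)O[Si](C)(C)C | intermediate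
18 | 1-{2-ethoxy-6-hydroxy-3,5-bis[(2,4,6-trimethoxy-3-methylphenyl)methyl]-4-[(trimethylsilyl)oxy]phenyl}butan-1-one | CCCC(=O)c1c(OCC)c(Cc2c(OC)cc(OC)c(C)c2OC)c(O[Si](C)(C)C)c(Cc2c(OC)cc(OC)c(C)c2OC)c1O | intermediate
19 | 1-{2-ethoxy-4,6-dihydroxy-3,5-bis[(2,4,6-trimethoxy-3-methylphenyl)methyl]phenyl}butan-1-one | CCCC(=O)c1c(OCC)c(Cc2c(OC)cc(OC)c(C)c2OC)c(O)c(Cc2c(OC)cc(OC)c(C)c2OC)c1O | intermediate
20 | butanoyl chloride | CCCC(Cl)=O | starting material
21 | 1-{3,5-bis[(3-butanoyl-2,4,6-trimethoxy-5-methylphenyl)methyl]-2-ethoxy-4,6-dihydroxyphenyl}butan-1-one | CCCC(=O)c1c(OCC)c(Cc2c(OC)c(C(=O)CCC)c(OC)c(C)c2OC)c(O)c(Cc2c(OC)c(C(=O)CCC)c(OC)c(C)c2OC)c1O | intermediate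
22 | 1-{3,5-bis[(3-butanoyl-2,4,6-trihydroxy-5-methylphenyl)methyl]-2,4,6-trihydroxyphenyl}butan-1-one | CCCC(=O)c1c(O)c(C)c(O)c(Cc2c(O)c(Cc3c(O)c(C)c(O)c(C(=O)CCC)c3O)c(O)c(C(=O)CCC)c2O)c1O | target

Total steps: 10. Longest linear sequence: 9 steps (steps 1 to 6, then 8 to 10); step 7 is a one-step side branch.

Steps most likely to fail

Step 8 (the proposed new method). The donor-substituted alkyne may be too slow a partner for the doubly branched diene below the temperature at which ethyl ynol ethers lose ethene. Diene hydrolysis, silyl transfer or ynone decomposition could then outrun bond formation, and a stepwise adduct could stop before ring closure. The fallback uses known chemistry and makes the bridges last. From 1, Friedel–Crafts acylation with 20 (AlCl3, CH2Cl2, 0 °C) would give 1-(2,4,6-trimethoxy-3-methylphenyl)butan-1-one F1, and BBr3 would free 1-(2,4,6-trihydroxy-3-methylphenyl)butan-1-one F2. Purchased 1-(2,4,6-trihydroxyphenyl)butan-1-one (CCCC(=O)c1c(O)cc(O)cc1O) would be aminomethylated twice with dimethyl(methylidene)ammonium iodide in a Mannich reaction to 1-{3,5-bis[(dimethylamino)methyl]-2,4,6-trihydroxyphenyl}butan-1-one F3. Heating F3 with two equivalents of F2 in dioxane would expel dimethylamine, and the ortho-quinone methides so formed would be captured by the one free ring carbon of F2. This is the classical manifold for methylene-bridged acylphloroglucinols and rejoins the route at 22.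

Step 9. Acid-promoted ipso attack by protons or by the acylium ion at the bridge-bearing ring carbons could cut or scramble the diarylmethane links, and acylation at the crowded ring A carbon could stay incomplete. The fallback sets out from 19 and reverses the last two operations. BBr3 would first give 1-{2,4,6-trihydroxy-3,5-bis[(2,4,6-trihydroxy-3-methylphenyl)methyl]phenyl}butan-1-one F4. C-acylation of the free-phenol rings A with 20 and AlCl3 in nitrobenzene (O-acylation and Fries rearrangement, the classical entry to acylphloroglucinols) can again occur only at the single free carbon of each ring A and rejoins the route at 22.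

Step 6. Deprotonation of the crowded, tetrasubstituted enol ether could be incomplete or misdirected (amide attack at silicon, C-silylation), and the diene, too heavy to distil, could hydrolyse during isolation and carry unreactive ketoester into the key step. The fallback sets out from 8 and introduces both silyl groups in one flask by soft enolisation with Me3SiOSO2CF3 (2.5 equiv) and Et3N in Et2O at 0 °C, a known direct route from β-keto esters to 1,3-bis(silyloxy)dienes. The lithium amide stage and compounds 9 and 10 are bypassed, and the route is rejoined at 11. This fallback makes no new compound (entry F0).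

Further compounds
F1 | step 8 | 1-(2,4,6-trimethoxy-3-methylphenyl)butan-1-one | CCCC(=O)c1c(OC)cc(OC)c(C)c1OC
F2 | step 8 | 1-(2,4,6-trihydroxy-3-methylphenyl)butan-1-one | CCCC(=O)c1c(O)cc(O)c(C)c1O
F3 | step 8 | 1-{3,5-bis[(dimethylamino)methyl]-2,4,6-trihydroxyphenyl}butan-1-one | CCCC(=O)c1c(O)c(CN(C)C)c(O)c(CN(C)C)c1O
F4 | step 9 | 1-{2,4,6-trihydroxy-3,5-bis[(2,4,6-trihydroxy-3-methylphenyl)methyl]phenyl}butan-1-one | CCCC(=O)c1c(O)c(Cc2c(O)cc(O)c(C)c2O)c(O)c(Cc2c(O)cc(O)c(C)c2O)c1O
F0 | step 6 | none | none
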